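**Plan**
- Retrosynthesis: the C2–O1 and C2–C3 bonds of both flavanones are cut back to an aryl aldehyde plus a 2-hydroxyaryl β-keto ester (unit 1 first, then unit 2). The acetyl group is then removed from C4a of unit 2, and ring B of unit 1 is cut at C3'–C4' and C5'–C6' into methyl coumalate and an aryl ethynyl ether.
- Enabling feature: the ether oxygen sits on C6 of ring A of unit 2, between the oxygens on C5 and C7, whereas ring B of unit 1 is a plain 1,4-disubstituted benzene. Its C4'–O and C1'–C map onto the O–C≡C of an ynol ether and the ester-bearing C5 of a 2-pyrone, so ring B can be grown on the crowded oxygen.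
- Forward: ring A of unit 2 comes from phloroglucinaldehyde (4-O-MOM, 2,6-di-O-benzyl, Dakin oxidation, ethynyl ether). Ring B follows by Diels–Alder/decarboxylation, then ring C of unit 2 and ring C of unit 1 by oxa-Michael closures, and hydrogenolysis ends the route.
- Stereochemistry: C2 and C2'' (both S) are set by the same chiral cinchona thiourea catalyst in the two oxa-Michael closures; no other stereocentre survives to the target.

Key step: step 6

Remark on naming: unit 1 is the flavanone whose ring B carries the ether oxygen; unit 2 (doubly primed locants) is the one whose ring A carries it at C6''.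
Remark on the catalyst: whichever thiourea pseudoenantiomer, quinine- or quinidine-derived, gives the 2S series in a trial of step 11 is used in steps 11 and 17.

**Route**

Step 1
Reactants: 1 2,4,6-trihydroxybenzaldehyde; 2 chloromethyl methyl ether
Product: 3 2,6-dihydroxy-4-(methoxymethoxy)benzaldehyde
Conditions: MOMCl (1.0 equiv), i-Pr2NEt (1.1 equiv), THF, 0 °C
Reagents that add atoms: chloromethyl methyl ether (2), COCCl
Why: Williamson-type O-alkylation should stop at the 4-hydroxyl, which is the most acidic phenol (para to the formyl group) and the only one not weakened by hydrogen bonding to the carbonyl.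

Step 2
Reactants: 3 2,6-dihydroxy-4-(methoxymethoxy)benzaldehyde; 4 benzyl bromide
Product: 5 2,6-bis(benzyloxy)-4-(methoxymethoxy)benzaldehyde
Conditions: BnBr (2.4 equiv), K2CO3, DMF, 60 °C
Reagents that add atoms: benzyl bromide (4), BrCc1ccccc1
Why: Williamson ether synthesis under warm carbonate conditions should benzylate both ortho hydroxyls, while the MOM acetal and the aldehyde are inert to K2CO3.

Step 3
Reactants: 5 2,6-bis(benzyloxy)-4-(methoxymethoxy)benzaldehyde; 6 3-chloroperoxybenzoic acid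
Product: 8 2,6-bis(benzyloxy)-4-(methoxymethoxy)phenol, via aryl formate 7 (not isolated)
Conditions: mCPBA, CH2Cl2, 0 °C to rt; then K2CO3 (cat.), MeOH, 0 °C, Ar
Reagents that add atoms: 3-chloroperoxybenzoic acid (6), OOC(=O)c1cccc(Cl)c1
Why: In this Baeyer–Villiger (Dakin-type) oxidation the electron-rich trialkoxyphenyl group should migrate in preference to hydride, and mild methanolysis of the formate frees the phenol flanked by the two benzyloxy groups without touching the MOM acetal.

Step 4
Reactants: 8 2,6-bis(benzyloxy)-4-(methoxymethoxy)phenol; 9 trichloroethylene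
Product: 10 1,3-bis(benzyloxy)-2-{[(E)-1,2-dichlorovinyl]oxy}-5-(methoxymethoxy)benzene
Conditions: ClCH=CCl2 (1.5 equiv), K2CO3, DMF, 70 °C, Ar
Reagents that add atoms: trichloroethylene (9), ClC=C(Cl)Cl
Why: Carbonate converts trichloroethylene into dichloroacetylene in the flask and the hindered phenoxide should add anti to this small linear electrophile, the established nucleophilic addition route from phenols to (E)-1,2-dichlorovinyl ethers.

Step 5
Reactants: 10 1,3-bis(benzyloxy)-2-{[(E)-1,2-dichlorovinyl]oxy}-5-(methoxymethoxy)benzene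
Product: 13 1,3-bis(benzyloxy)-2-(ethynyloxy)-5-(methoxymethoxy)benzene, via chloroethynyl ether 11 (not isolated), via lithium acetylide 12 (not isolated)
Conditions: n-BuLi (2.4 equiv), THF, −78 to −40 °C; then H2O, −78 °C; used at once
Reagents that add atoms: none
Why: Butyllithium should effect dehydrochlorination to the chloroalkyne and then chlorine–lithium exchange to the acetylide, which is protonated cold (the standard dichlorovinyl ether to ynol ether elimination), and benzyl and MOM ethers tolerate n-BuLi at this temperature.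

Step 6
Reactants: 13 1,3-bis(benzyloxy)-2-(ethynyloxy)-5-(methoxymethoxy)benzene; 14 methyl coumalate (methyl 2-oxo-2H-pyran-5-carboxylate)
Product: 16 methyl 4-[2,6-bis(benzyloxy)-4-(methoxymethoxy)phenoxy]benzoate, via bicyclic lactone 15 (not isolated)
Conditions: 14 (2 equiv), BHT (5 mol%), toluene, 110 °C, sealed tube, Ar
Reagents that add atoms: methyl coumalate (14), COC(=O)c1ccc(=O)oc1
Why: The oxygen-activated alkyne adds as dienophile across C3 and C6 of the electron-poor 2-pyrone in an inverse-electron-demand [4+2] cycloaddition, and the bridged 2-oxabicyclo[2.2.2]octadienone 15 then expels CO2 by retro-[4+2] to leave the benzene ring; the closest known reaction type is the Diels–Alder/decarboxylation of methyl coumalate with alkoxyalkynes, ynamines and enol ethers, which gives para-substituted benzoates. Ring B of unit 1 is closed intermolecularly through two new C–C bonds (C3'–C4' and C5'–C6') in a [4+2] mode and becomes aromatic in the cycloreversion, so no stereocentre is formed and none needs control. The selectivity required is para over meta orientation, and it should follow from polarity matching: the nucleophilic terminal CH carbon of 13 bonds to C6 of the pyrone, the electrophilic position β to the ester and vinylogous to the lactone carbonyl, which leaves the aryloxy-bearing carbon on C3 and therefore para to the ester. Because the bond to the crowded oxygen already exists in 13, the step only has to make carbon–carbon bonds remote from the two benzyloxy groups, and these groups also screen the ynol ether from adding to itself. An aryl ynol ether has no β-hydrogen on its oxygen substituent, so the retro-ene collapse to a ketene that limits alkyl ynol ethers on heating is closed, and benzyl, MOM and ester groups are inert to neutral heating.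

Step 7
Reactants: 16 methyl 4-[2,6-bis(benzyloxy)-4-(methoxymethoxy)phenoxy]benzoate; 17 N-iodosuccinimide
Product: 18 methyl 4-[2,6-bis(benzyloxy)-3-iodo-4-(methoxymethoxy)phenoxy]benzoate
Conditions: NIS (1.05 equiv), MeCN, 0 °C to rt, dark
Reagents that add atoms: N-iodosuccinimide (17), O=C1CCC(=O)N1I
Why: Electrophilic aromatic iodination should occur only on the tetraoxygenated ring, at either of the two equivalent carbons that lie ortho to the MOM ether, ortho to one benzyloxy group and para to the other, since the benzoate and benzyl rings are far less nucleophilic.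

Step 8
Reactants: 18 methyl 4-[2,6-bis(benzyloxy)-3-iodo-4-(methoxymethoxy)phenoxy]benzoate; 19 tributyl(1-ethoxyvinyl)stannane; 20 water
Product: 22 methyl 4-[3-acetyl-2,6-bis(benzyloxy)-4-hydroxyphenoxy]benzoate, via enol ether 21 (not isolated)
Conditions: 19 (1.3 equiv), PdCl2(PPh3)2 (5 mol%), toluene, 100 °C; then 3 M HCl, MeOH–THF, 50 °C
Reagents that add atoms: tributyl(1-ethoxyvinyl)stannane (19), CCCC[Sn](CCCC)(CCCC)C(=C)OCC; water (20), O
Why: Stille cross-coupling with the 1-ethoxyvinyl stannane (a masked acetyl group) followed by acid hydrolysis of the enol ether should give the methyl ketone without any Lewis acid that could strip a benzyl ether, and the same methanolic acid cleaves the MOM acetal next to the new carbonyl.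

Step 9
Reactants: 22 methyl 4-[3-acetyl-2,6-bis(benzyloxy)-4-hydroxyphenoxy]benzoate; 23 di-tert-butyl dicarbonate
Product: 24 methyl 4-{2,6-bis(benzyloxy)-3-[3-(tert-butoxy)-3-oxopropanoyl]-4-hydroxyphenoxy}benzoate
Conditions: LiN(SiMe3)2 (3.2 equiv), THF, −78 °C; Boc2O (1.05 equiv), −78 to −40 °C; then 1 M HCl, 0 °C
Reagents that add atoms: di-tert-butyl dicarbonate (23), CC(C)(C)OC(=O)OC(=O)OC(C)(C)C
Why: In this Claisen-type C-acylation the phenoxide–enolate dianion should attack Boc2O at carbon and the product is deprotonated at once by the excess amide, which prevents a second acylation, while the methyl benzoate is not attacked at −78 °C.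

Step 10
Reactants: 24 methyl 4-{2,6-bis(benzyloxy)-3-[3-(tert-butoxy)-3-oxopropanoyl]-4-hydroxyphenoxy}benzoate; 25 4-(benzyloxy)benzaldehyde
Product: 26 methyl 4-{2,6-bis(benzyloxy)-3-[3-[4-(benzyloxy)phenyl]-2-(tert-butoxycarbonyl)prop-2-enoyl]-4-hydroxyphenoxy}benzoate (E/Z mixture)
Conditions: piperidine (20 mol%), AcOH (20 mol%), 4 Å molecular sieves, toluene, rt
Reagents that add atoms: 4-(benzyloxy)benzaldehyde (25), O=Cc1ccc(OCc2ccccc2)cc1
Why: Knoevenagel condensation under piperidinium acetate with removal of water should give the alkylidene β-keto ester, the activated chalcone-type substrate for the ring closure.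

Step 11
Reactants: 26 methyl 4-{2,6-bis(benzyloxy)-3-[3-[4-(benzyloxy)phenyl]-2-(tert-butoxycarbonyl)prop-2-enoyl]-4-hydroxyphenoxy}benzoate (E/Z mixture)
Product: 28 methyl 4-{[(2S)-5,7-bis(benzyloxy)-2-[4-(benzyloxy)phenyl]-4-oxochroman-6-yl]oxy}benzoate, via chromanone 3-carboxylate 27 (not isolated)
Conditions: N-[3,5-bis(trifluoromethyl)phenyl]-N'-(6'-methoxycinchonan-9-yl)thiourea (10 mol%; 9-epi-quinine or 9-epi-quinidine pseudoenantiomer, chosen for the 2S configuration), toluene, −25 °C; then TsOH·H2O, 80 °C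
Reagents that add atoms: none
Why: In this catalytic asymmetric intramolecular oxa-Michael addition the thiourea binds the β-keto ester and the quinuclidine nitrogen activates the phenol, so the oxygen attacks one face of the alkylidene and the catalyst sets C2'' as S, after which acid cleaves the tert-butyl ester and the β-keto acid decarboxylates without touching C2''.

Step 12
Reactants: 28 methyl 4-{[(2S)-5,7-bis(benzyloxy)-2-[4-(benzyloxy)phenyl]-4-oxochroman-6-yl]oxy}benzoate
Product: 29 (2S)-5,7-bis(benzyloxy)-2-[4-(benzyloxy)phenyl]-6-[4-(hydroxymethyl)phenoxy]chroman-4-ol (C4 epimers)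
Conditions: LiAlH4, THF, 0 °C; H2O/aq. NaOH work-up (no acid)
Reagents that add atoms: none
Why: Hydride reduction takes the ester to the benzylic alcohol and, unavoidably, the ketone to the flavan-4-ol, which leaves C2'' untouched and creates a C4'' carbinol that is erased in the next step.

Step 13
Reactants: 29 (2S)-5,7-bis(benzyloxy)-2-[4-(benzyloxy)phenyl]-6-[4-(hydroxymethyl)phenoxy]chroman-4-ol (C4 epimers)
Product: 30 4-{[(2S)-5,7-bis(benzyloxy)-2-[4-(benzyloxy)phenyl]-4-oxochroman-6-yl]oxy}benzaldehyde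
Conditions: Dess–Martin periodinane (2.6 equiv), NaHCO3, CH2Cl2, 0 °C to rt
Reagents that add atoms: none
Why: Buffered Dess–Martin oxidation should restore the flavanone carbonyl and give the benzaldehyde in one operation under neutral conditions that neither ionise the electron-rich benzylic carbinol nor enolise the ketone.

Step 14
Reactants: 31 2,4,6-trihydroxyacetophenone; 4 benzyl bromide
Product: 32 1-[2,4-bis(benzyloxy)-6-hydroxyphenyl]ethan-1-one
Conditions: BnBr (2.05 equiv), K2CO3, DMF, rt
Reagents that add atoms: benzyl bromide (4), BrCc1ccccc1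
Why: Williamson benzylation should stop at the bis ether because the remaining ortho hydroxyl is strongly hydrogen-bonded to the acetyl carbonyl, the usual selectivity for phloroacetophenone.

Step 15
Reactants: 32 1-[2,4-bis(benzyloxy)-6-hydroxyphenyl]ethan-1-one; 23 di-tert-butyl dicarbonate
Product: 33 tert-butyl 3-[2,4-bis(benzyloxy)-6-hydroxyphenyl]-3-oxopropanoate
Conditions: LiN(SiMe3)2 (3.2 equiv), THF, −78 °C; Boc2O (1.05 equiv), −78 to −40 °C; then 1 M HCl, 0 °C
Reagents that add atoms: di-tert-butyl dicarbonate (23), CC(C)(C)OC(=O)OC(=O)OC(C)(C)C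
Why: The same Claisen-type C-acylation of the phenoxide–enolate dianion as in step 9 should give the β-keto ester.

Step 16
Reactants: 30 4-{[(2S)-5,7-bis(benzyloxy)-2-[4-(benzyloxy)phenyl]-4-oxochroman-6-yl]oxy}benzaldehyde; 33 tert-butyl 3-[2,4-bis(benzyloxy)-6-hydroxyphenyl]-3-oxopropanoate
Product: 34 tert-butyl 2-[2,4-bis(benzyloxy)-6-hydroxybenzoyl]-3-[4-({(2S)-5,7-bis(benzyloxy)-2-[4-(benzyloxy)phenyl]-4-oxochroman-6-yl}oxy)phenyl]prop-2-enoate (E/Z mixture)
Conditions: 33 (1.2 equiv), piperidine (20 mol%), AcOH (20 mol%), 4 Å molecular sieves, toluene, rt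
Reagents that add atoms: tert-butyl 3-[2,4-bis(benzyloxy)-6-hydroxyphenyl]-3-oxopropanoate (33), CC(C)(C)OC(=O)CC(=O)c1c(O)cc(OCc2ccccc2)cc1OCc1ccccc1
Why: In this Knoevenagel condensation only the β-keto ester, far more acidic than the C3'' methylene of the flavanone, should condense with the aldehyde, and the buffered amine at room temperature is mild enough to keep the existing flavanone closed.

Step 17
Reactants: 34 tert-butyl 2-[2,4-bis(benzyloxy)-6-hydroxybenzoyl]-3-[4-({(2S)-5,7-bis(benzyloxy)-2-[4-(benzyloxy)phenyl]-4-oxochroman-6-yl}oxy)phenyl]prop-2-enoate (E/Z mixture)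
Product: 36 (2S)-5,7-bis(benzyloxy)-2-[4-({(2S)-5,7-bis(benzyloxy)-2-[4-(benzyloxy)phenyl]-4-oxochroman-6-yl}oxy)phenyl]chroman-4-one, via chromanone 3-carboxylate 35 (not isolated)
Conditions: N-[3,5-bis(trifluoromethyl)phenyl]-N'-(6'-methoxycinchonan-9-yl)thiourea (10 mol%; 9-epi-quinine or 9-epi-quinidine pseudoenantiomer, chosen for the 2S configuration), toluene, −25 °C; then TsOH·H2O, 80 °C
Reagents that add atoms: none
Why: The same thiourea-catalysed asymmetric oxa-Michael addition and acid-induced decarboxylation should close ring C of unit 1, with C2 set as S by the catalyst alone because the existing C2'' centre is remote across the diaryl ether.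

Step 18
Reactants: 36 (2S)-5,7-bis(benzyloxy)-2-[4-({(2S)-5,7-bis(benzyloxy)-2-[4-(benzyloxy)phenyl]-4-oxochroman-6-yl}oxy)phenyl]chroman-4-one
Product: 37 (2S)-5,7-dihydroxy-2-(4-{[(2S)-5,7-dihydroxy-2-(4-hydroxyphenyl)-4-oxochroman-6-yl]oxy}phenyl)chroman-4-one (CNP0184214.1)
Conditions: H2 (1 atm), Pd/C (10% Pd), EtOAc–MeOH, rt
Reagents that add atoms: none
Why: Catalytic hydrogenolysis should remove the five benzyl ethers under neutral conditions that leave the flavanone carbonyls and C2–O1 bonds intact and, being free of acid and base, cannot open the rings and racemise C2 or C2''.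

**Compound list**
1 | 2,4,6-trihydroxybenzaldehyde | O=Cc1c(O)cc(O)cc1O | starting material
2 | chloromethyl methyl ether | COCCl | starting material
3 | 2,6-dihydroxy-4-(methoxymethoxy)benzaldehyde | O=Cc1c(O)cc(OCOC)cc1O | intermediate
4 | benzyl bromide | BrCc1ccccc1 | starting material
5 | 2,6-bis(benzyloxy)-4-(methoxymethoxy)benzaldehyde | O=Cc1c(OCc2ccccc2)cc(OCOC)cc1OCc1ccccc1 | intermediate
6 | 3-chloroperoxybenzoic acid | OOC(=O)c1cccc(Cl)c1 | starting material
7 | 2,6-bis(benzyloxy)-4-(methoxymethoxy)phenyl formate | O=COc1c(OCc2ccccc2)cc(OCOC)cc1OCc1ccccc1 | intermediate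
8 | 2,6-bis(benzyloxy)-4-(methoxymethoxy)phenol | Oc1c(OCc2ccccc2)cc(OCOC)cc1OCc1ccccc1 | intermediate
9 | trichloroethylene | ClC=C(Cl)Cl | starting material
10 | 1,3-bis(benzyloxy)-2-{[(E)-1,2-dichlorovinyl]oxy}-5-(methoxymethoxy)benzene | Cl/C=C(/Cl)Oc1c(OCc2ccccc2)cc(OCOC)cc1OCc1ccccc1 | intermediate
11 | 1,3-bis(benzyloxy)-2-[(chloroethynyl)oxy]-5-(methoxymethoxy)benzene | ClC#COc1c(OCc2ccccc2)cc(OCOC)cc1OCc1ccccc1 | intermediate
12 | lithium 2-[2,6-bis(benzyloxy)-4-(methoxymethoxy)phenoxy]ethynide | [Li]C#COc1c(OCc2ccccc2)cc(OCOC)cc1OCc1ccccc1 | intermediate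
13 | 1,3-bis(benzyloxy)-2-(ethynyloxy)-5-(methoxymethoxy)benzene | C#COc1c(OCc2ccccc2)cc(OCOC)cc1OCc1ccccc1 | intermediate
14 | methyl coumalate (methyl 2-oxo-2H-pyran-5-carboxylate) | COC(=O)c1ccc(=O)oc1 | starting material
15 | methyl 5-[2,6-bis(benzyloxy)-4-(methoxymethoxy)phenoxy]-3-oxo-2-oxabicyclo[2.2.2]octa-5,7-diene-7-carboxylate (racemic) | COC(=O)C1=CC2C(=O)OC1C=C2Oc1c(OCc2ccccc2)cc(OCOC)cc1OCc1ccccc1 | intermediate
16 | methyl 4-[2,6-bis(benzyloxy)-4-(methoxymethoxy)phenoxy]benzoate | COC(=O)c1ccc(Oc2c(OCc3ccccc3)cc(OCOC)cc2OCc2ccccc2)cc1 | intermediate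
17 | N-iodosuccinimide | O=C1CCC(=O)N1I | starting material
18 | methyl 4-[2,6-bis(benzyloxy)-3-iodo-4-(methoxymethoxy)phenoxy]benzoate | COC(=O)c1ccc(Oc2c(OCc3ccccc3)cc(OCOC)c(I)c2OCc2ccccc2)cc1 | intermediate
19 | tributyl(1-ethoxyvinyl)stannane | CCCC[Sn](CCCC)(CCCC)C(=C)OCC | starting material
20 | water | O | starting material
21 | methyl 4-[2,6-bis(benzyloxy)-3-(1-ethoxyvinyl)-4-(methoxymethoxy)phenoxy]benzoate | COC(=O)c1ccc(Oc2c(OCc3ccccc3)cc(OCOC)c(C(=C)OCC)c2OCc2ccccc2)cc1 | intermediate
22 | methyl 4-[3-acetyl-2,6-bis(benzyloxy)-4-hydroxyphenoxy]benzoate | COC(=O)c1ccc(Oc2c(OCc3ccccc3)cc(O)c(C(C)=O)c2OCc2ccccc2)cc1 | intermediate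
23 | di-tert-butyl dicarbonate | CC(C)(C)OC(=O)OC(=O)OC(C)(C)C | starting material
24 | methyl 4-{2,6-bis(benzyloxy)-3-[3-(tert-butoxy)-3-oxopropanoyl]-4-hydroxyphenoxy}benzoate | COC(=O)c1ccc(Oc2c(OCc3ccccc3)cc(O)c(C(=O)CC(=O)OC(C)(C)C)c2OCc2ccccc2)cc1 | intermediate
25 | 4-(benzyloxy)benzaldehyde | O=Cc1ccc(OCc2ccccc2)cc1 | starting material
26 | methyl 4-{2,6-bis(benzyloxy)-3-[3-[4-(benzyloxy)phenyl]-2-(tert-butoxycarbonyl)prop-2-enoyl]-4-hydroxyphenoxy}benzoate (E/Z mixture) | COC(=O)c1ccc(Oc2c(OCc3ccccc3)cc(O)c(C(=O)C(=Cc3ccc(OCc4ccccc4)cc3)C(=O)OC(C)(C)C)c2OCc2ccccc2)cc1 | intermediate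
27 | tert-butyl (2S)-5,7-bis(benzyloxy)-2-[4-(benzyloxy)phenyl]-6-[4-(methoxycarbonyl)phenoxy]-4-oxochromane-3-carboxylate (C3 epimers and enol) | COC(=O)c1ccc(Oc2c(OCc3ccccc3)cc3c(c2OCc2ccccc2)C(=O)C(C(=O)OC(C)(C)C)[C@@H](c2ccc(OCc4ccccc4)cc2)O3)cc1 | intermediate
28 | methyl 4-{[(2S)-5,7-bis(benzyloxy)-2-[4-(benzyloxy)phenyl]-4-oxochroman-6-yl]oxy}benzoate | COC(=O)c1ccc(Oc2c(OCc3ccccc3)cc3c(c2OCc2ccccc2)C(=O)C[C@@H](c2ccc(OCc4ccccc4)cc2)O3)cc1 | intermediate
29 | (2S)-5,7-bis(benzyloxy)-2-[4-(benzyloxy)phenyl]-6-[4-(hydroxymethyl)phenoxy]chroman-4-ol (C4 epimers) | OCc1ccc(Oc2c(OCc3ccccc3)cc3c(c2OCc2ccccc2)C(O)C[C@@H](c2ccc(OCc4ccccc4)cc2)O3)cc1 | intermediate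
30 | 4-{[(2S)-5,7-bis(benzyloxy)-2-[4-(benzyloxy)phenyl]-4-oxochroman-6-yl]oxy}benzaldehyde | O=Cc1ccc(Oc2c(OCc3ccccc3)cc3c(c2OCc2ccccc2)C(=O)C[C@@H](c2ccc(OCc4ccccc4)cc2)O3)cc1 | intermediate
31 | 2,4,6-trihydroxyacetophenone | CC(=O)c1c(O)cc(O)cc1O | starting material
32 | 1-[2,4-bis(benzyloxy)-6-hydroxyphenyl]ethan-1-one | CC(=O)c1c(O)cc(OCc2ccccc2)cc1OCc1ccccc1 | intermediate
33 | tert-butyl 3-[2,4-bis(benzyloxy)-6-hydroxyphenyl]-3-oxopropanoate | CC(C)(C)OC(=O)CC(=O)c1c(O)cc(OCc2ccccc2)cc1OCc1ccccc1 | intermediate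
34 | tert-butyl 2-[2,4-bis(benzyloxy)-6-hydroxybenzoyl]-3-[4-({(2S)-5,7-bis(benzyloxy)-2-[4-(benzyloxy)phenyl]-4-oxochroman-6-yl}oxy)phenyl]prop-2-enoate (E/Z mixture) | CC(C)(C)OC(=O)C(=Cc1ccc(Oc2c(OCc3ccccc3)cc3c(c2OCc2ccccc2)C(=O)C[C@@H](c2ccc(OCc4ccccc4)cc2)O3)cc1)C(=O)c1c(O)cc(OCc2ccccc2)cc1OCc1ccccc1 | intermediate
35 | tert-butyl (2S)-5,7-bis(benzyloxy)-2-[4-({(2S)-5,7-bis(benzyloxy)-2-[4-(benzyloxy)phenyl]-4-oxochroman-6-yl}oxy)phenyl]-4-oxochromane-3-carboxylate (C3 epimers and enol) | CC(C)(C)OC(=O)C1C(=O)c2c(OCc3ccccc3)cc(OCc3ccccc3)cc2O[C@@H]1c1ccc(Oc2c(OCc3ccccc3)cc3c(c2OCc2ccccc2)C(=O)C[C@@H](c2ccc(OCc4ccccc4)cc2)O3)cc1 | intermediate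
36 | (2S)-5,7-bis(benzyloxy)-2-[4-({(2S)-5,7-bis(benzyloxy)-2-[4-(benzyloxy)phenyl]-4-oxochroman-6-yl}oxy)phenyl]chroman-4-one | O=C1C[C@@H](c2ccc(Oc3c(OCc4ccccc4)cc4c(c3OCc3ccccc3)C(=O)C[C@@H](c3ccc(OCc5ccccc5)cc3)O4)cc2)Oc2cc(OCc3ccccc3)cc(OCc3ccccc3)c21 | intermediate
37 | (2S)-5,7-dihydroxy-2-(4-{[(2S)-5,7-dihydroxy-2-(4-hydroxyphenyl)-4-oxochroman-6-yl]oxy}phenyl)chroman-4-one | O=C1C[C@@H](c2ccc(Oc3c(O)cc4c(c3O)C(=O)C[C@@H](c3ccc(O)cc3)O4)cc2)Oc2cc(O)cc(O)c21 | target

**Count**
Total: 18 steps. Longest linear sequence: 16 steps (steps 1–13 and 16–18); steps 14 and 15 form the side branch to 33.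

**Steps most likely to fail**

1. Step 6. The terminal ynol ether 13 may oligomerise or pick up adventitious water on heating faster than the pyrone intercepts it, or the cycloaddition may need a temperature at which 13 no longer survives. Fallback: starting from phenol 8, a copper-catalysed Ullmann-type diaryl ether synthesis with methyl 4-iodobenzoate (CuI, that is monovalent copper iodide, with picolinic acid, K3PO4, DMSO, 90 °C), a protocol that accepts 2,6-disubstituted phenols, would give 16 directly and rejoin the route at 16. No new compound lies on this path.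

2. Step 11. Facial selectivity may be poor and closure slow, because the benzyloxy and aryloxy groups next to the ketone twist it out of the ring plane and weaken the two-point binding to the thiourea, and uncatalysed racemic closure may compete. Fallback: starting from hydroxy ketone 22, condensation with N,N-dimethylformamide dimethyl acetal (toluene, 90 °C) would give methyl 4-{2,6-bis(benzyloxy)-3-[(2E)-3-(dimethylamino)prop-2-enoyl]-4-hydroxyphenoxy}benzoate F1. Acid (HCl, CH2Cl2) would cyclise it to methyl 4-{[5,7-bis(benzyloxy)-4-oxo-4H-chromen-6-yl]oxy}benzoate F2. Enantioselective conjugate addition of 4-(benzyloxy)phenylboronic acid to this chromone, catalysed by Pd(OCOCF3)2 with the enantiomer of 4-tert-butyl-2-(pyridin-2-yl)oxazoline that leads to the 2S adduct (NH4PF6, H2O, 1,2-dichloroethane, 60 °C), would give 28 and rejoin the route there.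

3. Step 17. The amine catalysts of steps 16 and 17 may reopen the flavanone already present by retro-oxa-Michael reaction and erode C2'', and catalyst control in the new closure may be incomplete. Fallback: ketone 32 would be converted with Me3SiOTf and Et3N into 1,5-bis(benzyloxy)-3-(trimethylsilyloxy)-2-[1-(trimethylsilyloxy)vinyl]benzene F3. Starting from aldehyde 30, an enantioselective Mukaiyama aldol addition of this silyl enol ether under a chiral B-butyl oxazaborolidinone Lewis acid derived from N-tosyltryptophan (enantiomer chosen for the 3R adduct; EtCN, −78 °C; mild acidic desilylation) would give (3R)-1-[2,4-bis(benzyloxy)-6-hydroxyphenyl]-3-hydroxy-3-[4-({(2S)-5,7-bis(benzyloxy)-2-[4-(benzyloxy)phenyl]-4-oxochroman-6-yl}oxy)phenyl]propan-1-one F4. Mitsunobu cyclisation (PPh3, diisopropyl azodicarboxylate, THF, 0 °C) would close ring C with inversion to the 2S configuration and rejoin the route at 36, with no amine base used.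

**Further compounds**
F0 | step 6 | none | none
F1 | step 11 | methyl 4-{2,6-bis(benzyloxy)-3-[(2E)-3-(dimethylamino)prop-2-enoyl]-4-hydroxyphenoxy}benzoate | COC(=O)c1ccc(Oc2c(OCc3ccccc3)cc(O)c(C(=O)/C=C/N(C)C)c2OCc2ccccc2)cc1
F2 | step 11 | methyl 4-{[5,7-bis(benzyloxy)-4-oxo-4H-chromen-6-yl]oxy}benzoate | COC(=O)c1ccc(Oc2c(OCc3ccccc3)cc3occc(=O)c3c2OCc2ccccc2)cc1
F3 | step 17 | 1,5-bis(benzyloxy)-3-(trimethylsilyloxy)-2-[1-(trimethylsilyloxy)vinyl]benzene | C=C(O[Si](C)(C)C)c1c(O[Si](C)(C)C)cc(OCc2ccccc2)cc1OCc1ccccc1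
F4 | step 17 | (3R)-1-[2,4-bis(benzyloxy)-6-hydroxyphenyl]-3-hydroxy-3-[4-({(2S)-5,7-bis(benzyloxy)-2-[4-(benzyloxy)phenyl]-4-oxochroman-6-yl}oxy)phenyl]propan-1-one | O=C(C[C@@H](O)c1ccc(Oc2c(OCc3ccccc3)cc3c(c2OCc2ccccc2)C(=O)C[C@@H](c2ccc(OCc4ccccc4)cc2)O3)cc1)c1c(O)cc(OCc2ccccc2)cc1OCc1ccccc1
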